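A direct plan would set the ether carbon C8 first by Mitsunobu inversion of ethyl (S)-lactate A2 with 4-allyl-2,6-dimethoxyphenol A1 to the (R)-aryloxy ester A3, convert A3 through the Weinreb amide A4 into the ethynyl ketone A5, build ring B on A5 by Diels–Alder addition of 3,4-dimethoxyfuran A6 and acid-induced opening of the oxanorbornadiene A7 to the aryl ketone A8, and finish with a bulky-hydride reduction of the C7 ketone of A8.
Weak step, the cycloaddition and acid isomerisation that build ring B: from the labile furan A6 and the Michael-accepting terminal ynone A5 it would assemble a benzene ring that can be bought with its three oxygens in place; the cycloaddition is reversible, the bis(enol ether) A7 must survive acid, and the position of the phenol in A8 depends on which bridgehead C–O bond ionises.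
Weak step, the early Mitsunobu etherification and the carriage of C8: the phenol A1 is flanked by two methoxy groups (slow substitution, risk of elimination and of eroded enantiopurity), and C8 would then travel as an enolisable α-aryloxy carbonyl centre through Grignard, acid and basic hydride conditions.
Weak step, the final ketone reduction: the carbinol carbon C7 would be set alone and last by 1,2-induction, where Felkin–Anh and chelate pathways compete, so the threo or erythro outcome of the whole route would rest on one substrate-controlled step.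

**Retrosynthetic overview**
Numbering: ring A = 4-allyl-2,6-dimethoxyphenyl, ring B = 3-hydroxy-4,5-dimethoxyphenyl, C7 = benzylic carbinol carbon, C8 = ether carbon, C9 = methyl.
The C9 methyl next to the syn C7–OH/C8–OAr pair is read as a reduced carboxyl carbon, which makes the target a syn glycolate aldol product: the key disconnection is the C7–C8 bond, between a (ring A–O)acetyl imide (O, C8, C9) and a ring B aldehyde (C7).
Both rings are bought as arenes and none is formed; the C8–O bond is made first, by O-alkylation of the phenol with bromoacetic acid at a CH2 group where no stereocentre is at stake.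
One auxiliary-controlled aldol step then joins the two halves and sets C7 and C8 together; afterwards C9 is taken from imide to methyl (hydride cleavage, tosylation, hydride displacement) and the ring B phenol is unmasked.
The design has no Mitsunobu step at the hindered phenol, no α-aryloxy ketone at any stage, no separate reduction to set C7, and no ring construction.

Key step: step 4

Remark: compounds 1, 2, 4 and 7 are taken as purchasable; the silyl ether on ring B is the only protecting group.

Step 1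
Reactants: 1 4-allyl-2,6-dimethoxyphenol; 2 bromoacetic acid
Product: 3 2-(4-allyl-2,6-dimethoxyphenoxy)acetic acid
Conditions: 2 (1.5 equiv), NaOH (3.5 equiv), H2O, 90 °C; then aq. HCl to pH 1
Reagents that add atoms: none
Why: Williamson ether synthesis, in which the phenoxide displaces bromide from the primary α-halo carboxylate by SN2, a substitution that tolerates the two ortho methoxy groups and should leave the allyl group unisomerised at this temperature; no stereocentre is involved.

Step 2
Reactants: 3 2-(4-allyl-2,6-dimethoxyphenoxy)acetic acid; 4 (S)-4-benzyl-2-oxazolidinone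
Product: 6 (S)-3-[2-(4-allyl-2,6-dimethoxyphenoxy)acetyl]-4-benzyloxazolidin-2-one, via mixed pivalic anhydride 5 (not isolated)
Conditions: PivCl (1.1 equiv), Et3N (2.5 equiv), THF, −20 °C; then LiCl (1.2 equiv), 4 (1.0 equiv), −20 °C → rt
Reagents that add atoms: pivaloyl chloride, CC(C)(C)C(=O)Cl (its acyl group stays in 5 only)
Why: N-acylation of the oxazolidinone through the mixed pivalic anhydride under LiCl/Et3N activation, a one-flask protocol without strong base in which the nucleophile attacks the less hindered carbonyl of the anhydride; the auxiliary stereocentre is untouched.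

Step 3
Reactants: 7 3-hydroxy-4,5-dimethoxybenzaldehyde
Product: 8 3-(tert-butyldimethylsilyloxy)-4,5-dimethoxybenzaldehyde
Conditions: TBSCl (1.2 equiv), imidazole (2.5 equiv), DMF, rt
Reagents that add atoms: tert-butyldimethylsilyl chloride, CC(C)(C)[Si](C)(C)Cl
Why: Imidazole-promoted silylation of the phenol, which masks the acidic OH before the boron enolate chemistry and leaves the aldehyde untouched.

Step 4
Reactants: 6 (S)-3-[2-(4-allyl-2,6-dimethoxyphenoxy)acetyl]-4-benzyloxazolidin-2-one; 8 3-(tert-butyldimethylsilyloxy)-4,5-dimethoxybenzaldehyde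
Product: 11 (S)-3-[(2S,3R)-2-(4-allyl-2,6-dimethoxyphenoxy)-3-[3-(tert-butyldimethylsilyloxy)-4,5-dimethoxyphenyl]-3-hydroxypropanoyl]-4-benzyloxazolidin-2-one, via (Z)-dibutylboron enolate 9 (not isolated), via dibutylboron aldolate 10 (not isolated)
Conditions: 6, Bu2BOTf (1.2 equiv), i-Pr2NEt (1.4 equiv), CH2Cl2, −78 → 0 °C; 8 (1.2 equiv), −78 → 0 °C; pH 7 phosphate buffer, MeOH, 30% H2O2, 0 °C
Reagents that add atoms: dibutylboron triflate, CCCCB(CCCC)OS(=O)(=O)C(F)(F)F (boron stays in 9 and 10 only)
Why: Evans boron-mediated syn-aldol reaction of a glycolate-type imide: soft enolisation gives the (Z)-dibutylboron enolate 9, which adds to aldehyde 8 through a closed chair (Zimmerman–Traxler) transition state with the aryl group of the aldehyde equatorial, the imide carbonyl turned away from the enolate oxygen, and the benzyl group of the (S)-auxiliary shielding one enolate face. The closest known reaction type is the auxiliary-controlled syn-aldol addition of N-(alkoxyacetyl)- and N-(aryloxyacetyl)oxazolidinones to aromatic aldehydes. No ring is closed; the step forms the C7–C8 bond and so joins the ring A half to the ring B half. Both stereocentres arise together: the syn relation of C8–OAr and C7–OH follows from the enolate geometry and the chair, and the absolute sense from the auxiliary, which should give the (2S,3R) adduct, that is 7R,8R once C9 is reduced to methyl. The selectivity needed is a non-chelated transition state, and the boron atom secures it because its two butyl groups leave no free site for the aryl ether or methoxy oxygens; the aldehyde cannot enolise, and the allyl group and the silyl ether are spectators. Buffered H2O2 then cleaves the boron aldolate 10 without epimerising C8.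

Step 5
Reactants: 11 (S)-3-[(2S,3R)-2-(4-allyl-2,6-dimethoxyphenoxy)-3-[3-(tert-butyldimethylsilyloxy)-4,5-dimethoxyphenyl]-3-hydroxypropanoyl]-4-benzyloxazolidin-2-one
Product: 12 (1R,2R)-2-(4-allyl-2,6-dimethoxyphenoxy)-1-[3-(tert-butyldimethylsilyloxy)-4,5-dimethoxyphenyl]propane-1,3-diol
Conditions: LiBH4 (1.5 equiv), H2O (1.5 equiv), Et2O–THF, 0 °C; aq. NH4Cl
Reagents that add atoms: none
Why: Reductive cleavage of the N-acyloxazolidinone, in which hydride attacks the lithium-activated exocyclic carbonyl and takes C9 to the primary alcohol without touching C7, C8, the aryl silyl ether or the alkene, and the auxiliary is released for recovery.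

Step 6
Reactants: 12 (1R,2R)-2-(4-allyl-2,6-dimethoxyphenoxy)-1-[3-(tert-butyldimethylsilyloxy)-4,5-dimethoxyphenyl]propane-1,3-diol
Product: 13 (2R,3R)-2-(4-allyl-2,6-dimethoxyphenoxy)-3-[3-(tert-butyldimethylsilyloxy)-4,5-dimethoxyphenyl]-3-hydroxypropyl 4-methylbenzenesulfonate
Conditions: TsCl (1.15 equiv), Et3N (2 equiv), DMAP (5 mol %), CH2Cl2, 0 °C
Reagents that add atoms: p-toluenesulfonyl chloride, Cc1ccc(S(=O)(=O)Cl)cc1
Why: Kinetically selective sulfonylation of the primary C9 hydroxyl over the hindered secondary benzylic C7 hydroxyl, with no bond to a stereocentre broken.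

Step 7
Reactants: 13 (2R,3R)-2-(4-allyl-2,6-dimethoxyphenoxy)-3-[3-(tert-butyldimethylsilyloxy)-4,5-dimethoxyphenyl]-3-hydroxypropyl 4-methylbenzenesulfonate
Product: 15 (1R,2R)-2-(4-allyl-2,6-dimethoxyphenoxy)-1-(3-hydroxy-4,5-dimethoxyphenyl)propan-1-ol, via silyl ether 14 (not isolated)
Conditions: LiEt3BH (1 M in THF, 4 equiv), THF, 0 °C → rt; aq. NH4Cl, extraction, crude 14 taken on; then Bu4NF (1 M in THF, 1.5 equiv), THF, 0 °C → rt; aq. NH4Cl
Reagents that add atoms: none
Why: SN2 displacement of the primary tosylate by the strongly nucleophilic hydride LiEt3BH (the standard reduction of a 1,3-diol monotosylate to a methyl carbinol) turns C9 into methyl with C7 and C8 untouched, and after an aqueous wash that removes the lithium and boron species, which would otherwise bind fluoride, Bu4NF cleaves the aryl silyl ether of crude 14 to give the target.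

**Compound list**
1 | 4-allyl-2,6-dimethoxyphenol | C=CCc1cc(OC)c(O)c(OC)c1 | starting material
2 | bromoacetic acid | OC(=O)CBr | starting material
3 | 2-(4-allyl-2,6-dimethoxyphenoxy)acetic acid | C=CCc1cc(OC)c(OCC(=O)O)c(OC)c1 | intermediate
4 | (S)-4-benzyl-2-oxazolidinone | O=C1OC[C@H](Cc2ccccc2)N1 | starting material
5 | 2-(4-allyl-2,6-dimethoxyphenoxy)acetic pivalic anhydride | C=CCc1cc(OC)c(OCC(=O)OC(=O)C(C)(C)C)c(OC)c1 | intermediate
6 | (S)-3-[2-(4-allyl-2,6-dimethoxyphenoxy)acetyl]-4-benzyloxazolidin-2-one | C=CCc1cc(OC)c(OCC(=O)N2[C@@H](Cc3ccccc3)COC2=O)c(OC)c1 | intermediate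
7 | 3-hydroxy-4,5-dimethoxybenzaldehyde | O=Cc1cc(O)c(OC)c(OC)c1 | starting material
8 | 3-(tert-butyldimethylsilyloxy)-4,5-dimethoxybenzaldehyde | O=Cc1cc(O[Si](C)(C)C(C)(C)C)c(OC)c(OC)c1 | intermediate
9 | (Z)-dibutylboron enolate of 6 | C=CCc1cc(OC)c(O/C=C(\OB(CCCC)CCCC)N2[C@@H](Cc3ccccc3)COC2=O)c(OC)c1 | intermediate
10 | dibutylboron aldolate of 11 (O-boryl at C7) | C=CCc1cc(OC)c(O[C@H](C(=O)N2[C@@H](Cc3ccccc3)COC2=O)[C@H](OB(CCCC)CCCC)c4cc(O[Si](C)(C)C(C)(C)C)c(OC)c(OC)c4)c(OC)c1 | intermediate
11 | (S)-3-[(2S,3R)-2-(4-allyl-2,6-dimethoxyphenoxy)-3-[3-(tert-butyldimethylsilyloxy)-4,5-dimethoxyphenyl]-3-hydroxypropanoyl]-4-benzyloxazolidin-2-one | C=CCc1cc(OC)c(O[C@H](C(=O)N2[C@@H](Cc3ccccc3)COC2=O)[C@H](O)c4cc(O[Si](C)(C)C(C)(C)C)c(OC)c(OC)c4)c(OC)c1 | intermediate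
12 | (1R,2R)-2-(4-allyl-2,6-dimethoxyphenoxy)-1-[3-(tert-butyldimethylsilyloxy)-4,5-dimethoxyphenyl]propane-1,3-diol | C=CCc1cc(OC)c(O[C@H](CO)[C@H](O)c2cc(O[Si](C)(C)C(C)(C)C)c(OC)c(OC)c2)c(OC)c1 | intermediate
13 | (2R,3R)-2-(4-allyl-2,6-dimethoxyphenoxy)-3-[3-(tert-butyldimethylsilyloxy)-4,5-dimethoxyphenyl]-3-hydroxypropyl 4-methylbenzenesulfonate | C=CCc1cc(OC)c(O[C@H](COS(=O)(=O)c2ccc(C)cc2)[C@H](O)c3cc(O[Si](C)(C)C(C)(C)C)c(OC)c(OC)c3)c(OC)c1 | intermediate
14 | (1R,2R)-2-(4-allyl-2,6-dimethoxyphenoxy)-1-[3-(tert-butyldimethylsilyloxy)-4,5-dimethoxyphenyl]propan-1-ol | C=CCc1cc(OC)c(O[C@H](C)[C@H](O)c2cc(O[Si](C)(C)C(C)(C)C)c(OC)c(OC)c2)c(OC)c1 | intermediate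
15 | (1R,2R)-2-(4-allyl-2,6-dimethoxyphenoxy)-1-(3-hydroxy-4,5-dimethoxyphenyl)propan-1-ol | C=CCc1cc(OC)c(O[C@H](C)[C@H](O)c2cc(O)c(OC)c(OC)c2)c(OC)c1 | target

**Step count and risks**
Total step count: 7. Longest linear sequence: 6 steps (steps 1, 2, 4, 5, 6, 7; step 3 is the side branch).

Steps most likely to fail:

1. Step 4 (aldol addition). The addition to the electron-rich aldehyde may be slow, and partial reversal of the aldolate on warming would erode the syn selectivity. The fallback sets the two stereocentres by a reduction under dynamic kinetic resolution; it sets out from 3 and 8 and comes back to the route at 12. Acid 3 would be esterified (MeI, K2CO3, DMF) to methyl 2-(4-allyl-2,6-dimethoxyphenoxy)acetate F1. Its lithium enolate (LiN(i-Pr)2, THF, −78 °C) would add to 8 to give methyl 2-(4-allyl-2,6-dimethoxyphenoxy)-3-[3-(tert-butyldimethylsilyloxy)-4,5-dimethoxyphenyl]-3-hydroxypropanoate F2 as a stereoisomer mixture. Oxidation (Dess–Martin periodinane, NaHCO3, CH2Cl2) would give the configurationally labile β-keto ester methyl 2-(4-allyl-2,6-dimethoxyphenoxy)-3-[3-(tert-butyldimethylsilyloxy)-4,5-dimethoxyphenyl]-3-oxopropanoate F3. Noyori–Ikariya transfer hydrogenation (RuCl(p-cymene)[(S,S)-TsDPEN], HCO2H/Et3N) should funnel both enantiomers of F3 into the syn ester methyl (2S,3R)-2-(4-allyl-2,6-dimethoxyphenoxy)-3-[3-(tert-butyldimethylsilyloxy)-4,5-dimethoxyphenyl]-3-hydroxypropanoate F4, and LiBH4 in THF would reduce F4 to diol 12.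

2. Step 7 (hydride displacement). The C7 alkoxide formed by the hydride may trigger fragmentation of the C7–C8 bond or oxetane closure, or hydride may attack at sulfur and return the diol. The fallback takes the C7 hydroxyl out of play before the displacement; it sets out from 13 and comes back to the route at 15. Silylation of 13 (Et3SiOTf, 2,6-lutidine, CH2Cl2, −78 °C) would give (2R,3R)-2-(4-allyl-2,6-dimethoxyphenoxy)-3-[3-(tert-butyldimethylsilyloxy)-4,5-dimethoxyphenyl]-3-(triethylsilyloxy)propyl 4-methylbenzenesulfonate F6. LiEt3BH in THF should reduce F6 to (1R,2R)-2-(4-allyl-2,6-dimethoxyphenoxy)-1-[3-(tert-butyldimethylsilyloxy)-4,5-dimethoxyphenyl]-1-(triethylsilyloxy)propane F7, and Bu4NF in THF would then remove both silyl groups to give 15.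

3. Step 5 (reductive removal of the auxiliary). Hydride may attack the ring carbonyl of the oxazolidinone, or the basic medium may induce retro-aldol cleavage. The fallback separates acyl transfer from reduction; it sets out from 11 and comes back to the route at 12. LiSEt (from EtSH and n-BuLi, THF, 0 °C) would transfer the acyl group to sulfur and give S-ethyl (2S,3R)-2-(4-allyl-2,6-dimethoxyphenoxy)-3-[3-(tert-butyldimethylsilyloxy)-4,5-dimethoxyphenyl]-3-hydroxypropanethioate F5, and NaBH4 in EtOH would reduce F5 to diol 12.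

**Further compounds**
F1 | step 4 | methyl 2-(4-allyl-2,6-dimethoxyphenoxy)acetate | C=CCc1cc(OC)c(OCC(=O)OC)c(OC)c1
F2 | step 4 | methyl 2-(4-allyl-2,6-dimethoxyphenoxy)-3-[3-(tert-butyldimethylsilyloxy)-4,5-dimethoxyphenyl]-3-hydroxypropanoate (stereoisomer mixture) | C=CCc1cc(OC)c(OC(C(=O)OC)C(O)c2cc(O[Si](C)(C)C(C)(C)C)c(OC)c(OC)c2)c(OC)c1
F3 | step 4 | methyl 2-(4-allyl-2,6-dimethoxyphenoxy)-3-[3-(tert-butyldimethylsilyloxy)-4,5-dimethoxyphenyl]-3-oxopropanoate (racemic) | C=CCc1cc(OC)c(OC(C(=O)OC)C(=O)c2cc(O[Si](C)(C)C(C)(C)C)c(OC)c(OC)c2)c(OC)c1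
F4 | step 4 | methyl (2S,3R)-2-(4-allyl-2,6-dimethoxyphenoxy)-3-[3-(tert-butyldimethylsilyloxy)-4,5-dimethoxyphenyl]-3-hydroxypropanoate | C=CCc1cc(OC)c(O[C@H](C(=O)OC)[C@H](O)c2cc(O[Si](C)(C)C(C)(C)C)c(OC)c(OC)c2)c(OC)c1
F5 | step 5 | S-ethyl (2S,3R)-2-(4-allyl-2,6-dimethoxyphenoxy)-3-[3-(tert-butyldimethylsilyloxy)-4,5-dimethoxyphenyl]-3-hydroxypropanethioate | C=CCc1cc(OC)c(O[C@H](C(=O)SCC)[C@H](O)c2cc(O[Si](C)(C)C(C)(C)C)c(OC)c(OC)c2)c(OC)c1
F6 | step 7 | (2R,3R)-2-(4-allyl-2,6-dimethoxyphenoxy)-3-[3-(tert-butyldimethylsilyloxy)-4,5-dimethoxyphenyl]-3-(triethylsilyloxy)propyl 4-methylbenzenesulfonate | C=CCc1cc(OC)c(O[C@H](COS(=O)(=O)c2ccc(C)cc2)[C@H](O[Si](CC)(CC)CC)c3cc(O[Si](C)(C)C(C)(C)C)c(OC)c(OC)c3)c(OC)c1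
F7 | step 7 | (1R,2R)-2-(4-allyl-2,6-dimethoxyphenoxy)-1-[3-(tert-butyldimethylsilyloxy)-4,5-dimethoxyphenyl]-1-(triethylsilyloxy)propane | C=CCc1cc(OC)c(O[C@H](C)[C@H](O[Si](CC)(CC)CC)c2cc(O[Si](C)(C)C(C)(C)C)c(OC)c(OC)c2)c(OC)c1
A1 | direct plan | 4-allyl-2,6-dimethoxyphenol | C=CCc1cc(OC)c(O)c(OC)c1
A2 | direct plan | ethyl (S)-lactate | C[C@H](O)C(=O)OCC
A3 | direct plan | ethyl (R)-2-(4-allyl-2,6-dimethoxyphenoxy)propanoate | C=CCc1cc(OC)c(O[C@H](C)C(=O)OCC)c(OC)c1
A4 | direct plan | (R)-2-(4-allyl-2,6-dimethoxyphenoxy)-N-methoxy-N-methylpropanamide | C=CCc1cc(OC)c(O[C@H](C)C(=O)N(C)OC)c(OC)c1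
A5 | direct plan | (R)-4-(4-allyl-2,6-dimethoxyphenoxy)pent-1-yn-3-one | C=CCc1cc(OC)c(O[C@H](C)C(=O)C#C)c(OC)c1
A6 | direct plan | 3,4-dimethoxyfuran | COc1cocc1OC
A7 | direct plan | (2R)-2-(4-allyl-2,6-dimethoxyphenoxy)-1-(5,6-dimethoxy-7-oxabicyclo[2.2.1]hepta-2,5-dien-2-yl)propan-1-one (mixture of bridgehead diastereomers) | C=CCc1cc(OC)c(O[C@H](C)C(=O)C2=CC3OC2C(OC)=C3OC)c(OC)c1
A8 | direct plan | (R)-2-(4-allyl-2,6-dimethoxyphenoxy)-1-(3-hydroxy-4,5-dimethoxyphenyl)propan-1-one | C=CCc1cc(OC)c(O[C@H](C)C(=O)c2cc(O)c(OC)c(OC)c2)c(OC)c1
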